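## Analysis of the target

Compound 26, (3S,5S,9R,10S)-3-hydroxy-2-oxolabda-7,13E-dien-15-yl acetate, is a bicyclic diterpenoid of the ent-labdane series: a trans-fused decalin (ring A: C1–C5 and C10; ring B: C5–C10) with a six-carbon chain (C11–C16) on C9. Ring A carries an α-ketol (C2 ketone, C3 hydroxyl) next to the quaternary gem-dimethyl carbon C4. Ring B carries the trisubstituted C7=C8 alkene with the C17 methyl group, and the chain an E-trisubstituted C13=C14 alkene ending in the primary allylic acetate at C15. The four stereocentres are related as follows: H5 and the C20 methyl on C10 are trans (the ring fusion), C11 on C9 is equatorial and cis to C20, and O3 is equatorial on the face of C20. Sensitive groups are the 3-hydroxy-2-ketone (it can epimerise at C3 or shift to the 2-hydroxy-3-ketone under base), the allylic acetate (not compatible with enolates, hydrides or zerovalent palladium) and the acid-labile trisubstituted alkenes. The synthesis is hard because the quaternary C10 lies between two stereocentres in the unnatural enantiomeric series, C2 and C3 are oxidised differently next to a quaternary carbon, the ring B alkene must sit at C7=C8 only, and two hydroxyls must be told apart at the end. The plan rests on one feature: the methine C5 is bonded to C4 (CMe2), C6 and C10 (C–CH3), so C4 together with ring B is the carbon skeleton of verbenone, with C8 as carbonyl carbon, C10 as methyl-bearing β-carbon, C5 and C7 as bridgeheads, C6 as methylene bridge and C4 as gem-dimethyl bridge from C5 to C7. Only the bond C4–C7 has to be exchanged for C4–C3, and (1S)-verbenone has C5 in the configuration of 26.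

## Retrosynthetic reasoning

**26 ⇒ 25 ⇒ 24 (C15–O acetyl, then the silyl ethers).** The acetate is cut first because an allylic acetate would not survive the enolate, fluoride or palladium steps. Diol 25 has one unhindered primary allylic hydroxyl and one secondary hydroxyl between C4 and the C2 carbonyl, so acylation can be selective. Both oxygens are carried as silyl ethers in 24 and released together without base.

**24 ⇒ 23 ⇒ 22 (C8–C17).** The C17 methyl is cut at the sp2 carbon C8. An enol triflate 23 with the double bond already at C7=C8 fixes the alkene position in the coupling. 23 goes back to the silyl enol ether 22, in which the C8 oxygen of verbenone is still present. No regioselective enolisation of a decalone is needed, and C9 never becomes enolisable in the decalin.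

**22 ⇒ 18 (C3–C4 cut, C4–C7 re-formed).** This is the key disconnection. Cutting ring A between C3 and C4 and reconnecting C4 to C7 gives the bicyclo[3.1.1]heptanone 18. Its C8 ketone is the verbenone carbonyl, and the C1–C3 unit on C10 is a Z enediol bis-silyl ether. Forward, a catalytic silyl Lewis acid must open the cyclobutane bond α to the carbonyl and the enol ether carbon C3 must take the resulting C4 cation. What is gained is ring A, the 2-keto-3-oxy pattern, the gem-dimethyl carbon and the C7=C8 enol ether in one isomerisation. The ring fusion is already fixed in 18 by C5 and C10.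

**18 ⇒ 17 ⇒ 16 (enediol ether from an α-silyloxy aldehyde).** The enediol ether is traced to aldehyde 17 rather than to a 2-ketone. The aldehyde has a single α-hydrogen (on C2), so the enol ether is regiodefined, and it is silylated far more readily than the hindered C8 ketone. 17 comes from the bis(triethylsilyl) ether 16 by direct oxidation of the primary silyl ether.

**16 ⇒ 14 ⇒ 12 + 6 (C9–C11, then the C9 configuration).** The chain is attached by enolate alkylation of ketone 12 with iodide 6. Only C9 can enolise, since C7 is a bridgehead. The electrophile enters anti to the gem-dimethyl bridge, which gives 14, the wrong C9 epimer. The configuration is therefore set in a separate step: the enolate of 14 is protonated from the same open face, which places C11 on the bridge side, cis to C20, as in 16.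

**12 ⇒ 11 ⇒ 10 ⇒ 7 + 8 (C2/C3 oxygens, then C1–C10).** The two oxygens come from dihydroxylation of the allyl group of 10. This is done before the alkylation, because afterwards the trisubstituted chain alkene would compete. The bond C1–C10 is cut to (1S)-verbenone 7 and allylmagnesium bromide 8. A copper-mediated conjugate addition anti to the bridge makes C10 quaternary, with C20 syn and the C1 chain anti to C4. This is the arrangement that later gives the trans fusion.

**6 ⇒ 5 ⇒ 4 ⇒ 3 ⇒ 1 (C13–C16 and C14–C15).** The E-trisubstituted alkene of the chain is cut at the methyl group and at C15. Carboalumination of the terminal alkyne 1 followed by trapping with a one-carbon electrophile gives 3 with defined geometry. Exchange of protecting groups and iodination lead to 6.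

## Alternatives that were turned down

**Alternative 1:** The cut runs through C9–C10 and C1–C8. Ring A is made first as the enone A1, methyl 3-[5-(tert-butyldimethylsilyloxy)-2,6,6-trimethyl-4-oxocyclohex-2-en-1-yl]propanoate. The quaternary C10 is then created by [2+2] photocycloaddition with allene A2, which should give the methylenecyclobutane A3 with the new C9–C10 bond on the face away from the C5 arm.
- For it: enone–allene photocycloaddition is known chemistry with dependable head-to-head regiochemistry. It builds C10 without an ionic intermediate, and the C3 oxygen is in place early. On the certainty of the bond-forming event it is stronger than the chosen plan, whose key step has no direct precedent.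
- Against it: in A3, C9 is a bare methylene. The C9 chain and its stereocentre, the opening of the four-membered ring at C1–C8, the closure of ring B from the ester arm onto C8, the C17 methyl and the C7=C8 alkene all remain to be done after the key step. A1, with C3 and C5 flanking the quaternary C4, has no chiral-pool source.
- Comparison: the chosen plan starts from a material that already holds C5, C4 with both methyls, all ring B carbons and the C8 oxygen. After its key step only a methyl group and an acetate are missing.

**Alternative 2:** Both rings are cut at once, through C8–C9 and C1–C10. An acyclic enyne A4 carries the C7≡C8 alkyne, the E C9=C10 alkene and a C1=C2 silyl enol ether. It is treated with the gold catalyst A5, which is the monovalent gold complex Ph3PAuNTf2. C9 should add to the gold-bound C8 (6-endo-dig), C1 should trap the C10 cation, and protodeauration should leave the C7=C8 alkene, giving the 3-O-silyl ether A6 of the target.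
- For it: it forms two rings, two C–C bonds and the C9 and C10 stereocentres in one operation, and the C7=C8 alkene with its methyl comes for free. A6 is one deprotection from 26, so on step economy after the key step it is clearly stronger than the chosen plan, which needs four more steps.
- Against it: a 1,5-enyne has several competing gold pathways (5-endo closure, cyclopropyl carbene formation, skeletal shifts). C9 and C10 are controlled only by a chair preference relative to C5 next to a quaternary carbon. The allylic acetate and the second trisubstituted alkene are exposed to the carbophilic Lewis acid A5. A4 itself is a long asymmetric synthesis.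
- Comparison: the chosen plan uses a rigid bicyclic template in which the ring fusion is fixed before any cation forms. Its key step sets one stereocentre only, and that one can be corrected by equilibration.

**Alternative 3:** The decalin is not built but taken from andrographolide A7, an abundant lactone of the same ent-labdane series. The disconnection falls in the chain, at C13–C16 and C14–C15. A terminal alkyne A8 (C13≡C14), obtained by degradation of A7, undergoes Negishi carboalumination (zirconium-catalysed syn addition of a methyl–aluminium bond). The alkenylalane A9 is trapped with formaldehyde A10 to give the allylic alcohol A11.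
- For it: all four ring stereocentres and the C3 oxygen come from nature in the right absolute configuration. The key step is a well-tried reaction with high E selectivity (the same reaction is used here for iodide 6). On stereochemical security it is stronger than the chosen plan.
- Against it: A7 has oxygen in the wrong places. The C19 hydroxymethyl must be reduced to methyl at a neopentyl position. The exocyclic C8=C17 alkene must be moved to C7=C8 without leakage to C8=C9. The butenolide must be cut back to C12 and extended again. After A11 the C2 ketone is still missing and needs oxidation at C3, hydroxylation at C2 and a ketol transposition. The sequence is long and redox-heavy.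
- Comparison: the chosen plan delivers the 2-oxo-3-oxy pattern and the C8 enol handle directly from one step, and does not depend on the substitution pattern of a natural product.

Key step: step 12

## Remarks on the chemistry

- In the discussion, atoms carry labdane numbers (C1–C20) in all compounds, including the bicyclic ones (verbenone carbonyl carbon = C8, α-carbon = C9, β-carbon = C10, bridgeheads = C5 and C7, methylene bridge = C6, gem-dimethyl bridge = C4). Locants and descriptors inside systematic names follow the bicyclo[3.1.1]heptane numbering.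
- Assumption: (1S)-(−)-verbenone is the (1S,5S) enantiomer drawn as 7. Silyl ether 1 is taken as a commercial material (it is the TBS ether of but-3-yn-1-ol).
- Compounds 11, 12, 14, 16 and 17 are mixtures of the two epimers at C2, which becomes sp2 in 18.

## Route

Step 1
Reactants: 1 tert-butyl(but-3-yn-1-yloxy)dimethylsilane
Product: 3 (2E)-5-(tert-butyldimethylsilyloxy)-3-methylpent-2-en-1-ol, via alkenylalane 2 (not isolated)
Conditions: Me3Al, Cp2ZrCl2 (0.2 equiv), CH2Cl2, 0 °C to rt; then n-BuLi, (CH2O)n, THF, −78 °C to rt
Reagents that add atoms: trimethylaluminium, C[Al](C)C; formaldehyde (as paraformaldehyde), C=O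
Why: Negishi carboalumination: Cp2ZrCl2-catalysed syn addition of a methyl–aluminium bond to the terminal alkyne places the methyl group on the inner carbon (C13) and aluminium on C14 on the same side. After activation with n-BuLi the alkenyl–aluminium bond of 2 adds to formaldehyde with retention, which fixes the E alkene and brings in C15.

Step 2
Reactants: 3 (2E)-5-(tert-butyldimethylsilyloxy)-3-methylpent-2-en-1-ol
Product: 4 (2E)-5-(tert-butyldimethylsilyloxy)-1-(tert-butyldiphenylsilyloxy)-3-methylpent-2-ene
Conditions: TBDPSCl, imidazole, CH2Cl2, 0 °C to rt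
Reagents that add atoms: tert-butylchlorodiphenylsilane, CC(C)(C)[Si](Cl)(c1ccccc1)c1ccccc1
Why: Silylation of a primary allylic alcohol. The TBDPS group is chosen because it outlasts the acid of step 3 and the Lewis acids of steps 11 and 12.

Step 3
Reactants: 4 (2E)-5-(tert-butyldimethylsilyloxy)-1-(tert-butyldiphenylsilyloxy)-3-methylpent-2-ene
Product: 5 (3E)-5-(tert-butyldiphenylsilyloxy)-3-methylpent-3-en-1-ol
Conditions: PPTS (cat.), MeOH, rt
Reagents that add atoms: none
Why: Acid-catalysed methanolysis removes a primary TBS ether far faster than a TBDPS ether, so the two primary oxygens are told apart.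

Step 4
Reactants: 5 (3E)-5-(tert-butyldiphenylsilyloxy)-3-methylpent-3-en-1-ol
Product: 6 tert-butyl{[(2E)-5-iodo-3-methylpent-2-en-1-yl]oxy}diphenylsilane
Conditions: I2, PPh3, imidazole, CH2Cl2, 0 °C
Reagents that add atoms: iodine, II
Why: Appel-type iodination: the alkoxyphosphonium ion is displaced by iodide at the primary carbon in an SN2 step. The allylic silyl ether is not touched.

Step 5
Reactants: 7 (1S,5S)-4,6,6-trimethylbicyclo[3.1.1]hept-3-en-2-one [(1S)-(−)-verbenone]; 8 allylmagnesium bromide
Product: 10 (1S,4S,5S)-4,6,6-trimethyl-4-(prop-2-en-1-yl)bicyclo[3.1.1]heptan-2-one (allyl group anti to the gem-dimethyl bridge), via trimethylsilyl enol ether 9 (not isolated)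
Conditions: CuBr·SMe2, LiCl, TMSCl, THF, −78 °C; then 1 M HCl, 0 °C
Reagents that add atoms: none
Why: Conjugate addition of the Grignard-derived allylcopper in the presence of TMSCl, the known way to force an allyl group into the 1,4-mode even with β,β-disubstituted enones. The reagent attacks C10 from the face away from the gem-dimethyl bridge, so C10 becomes quaternary with the allyl group (C1–C3) anti and the methyl group (C20) syn to the bridge. The silyl enol ether 9 is hydrolysed on work-up.

Step 6
Reactants: 10 (1S,4S,5S)-4,6,6-trimethyl-4-(prop-2-en-1-yl)bicyclo[3.1.1]heptan-2-one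
Product: 11 (1S,4S,5S)-4-(2,3-dihydroxypropyl)-4,6,6-trimethylbicyclo[3.1.1]heptan-2-one as a mixture of C2 epimers
Conditions: OsO4 (2 mol %), NMO, acetone/H2O, rt
Reagents that add atoms: N-methylmorpholine N-oxide, C[N+]1([O-])CCOCC1; water, O
Why: Upjohn dihydroxylation of the only alkene. It is done before the side chain is attached because its electron-rich trisubstituted alkene would compete for OsO4. The configuration at C2 is of no consequence, as C2 becomes sp2 in step 11.

Step 7
Reactants: 11 (1S,4S,5S)-4-(2,3-dihydroxypropyl)-4,6,6-trimethylbicyclo[3.1.1]heptan-2-one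
Product: 12 (1S,4S,5S)-4-[2,3-bis(triethylsilyloxy)propyl]-4,6,6-trimethylbicyclo[3.1.1]heptan-2-one
Conditions: TESCl, imidazole, DMAP (cat.), CH2Cl2, 0 °C to rt
Reagents that add atoms: chlorotriethylsilane, CC[Si](Cl)(CC)CC
Why: Silylation of both hydroxyls. Triethylsilyl is chosen because a primary triethylsilyl ether can be oxidised directly in step 10, and because the group left on O2 becomes the chain-carrying silyl group of step 12.

Step 8
Reactants: 12 (1S,4S,5S)-4-[2,3-bis(triethylsilyloxy)propyl]-4,6,6-trimethylbicyclo[3.1.1]heptan-2-one; 6 tert-butyl{[(2E)-5-iodo-3-methylpent-2-en-1-yl]oxy}diphenylsilane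
Product: 14 (1S,3R,4R,5R)-4-[2,3-bis(triethylsilyloxy)propyl]-3-[(3E)-5-(tert-butyldiphenylsilyloxy)-3-methylpent-3-en-1-yl]-4,6,6-trimethylbicyclo[3.1.1]heptan-2-one in the 9-epi series (C11 anti to the gem-dimethyl bridge), via lithium enolate 13 (not isolated)
Conditions: LDA, THF, −78 °C; then 6, HMPA, −78 to −20 °C
Reagents that add atoms: none
Why: Enolate alkylation: only C9 can be deprotonated (C7 is a bridgehead of the bicyclo[3.1.1]heptane), and the lithium enolate 13 displaces the primary iodide in THF/HMPA (SN2). The electrophile comes from the face away from the gem-dimethyl bridge, so C11 ends up cis to the C1 chain, the C9 epimer of what the target needs.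

Step 9
Reactants: 14 (1S,3R,4R,5R)-4-[2,3-bis(triethylsilyloxy)propyl]-3-[(3E)-5-(tert-butyldiphenylsilyloxy)-3-methylpent-3-en-1-yl]-4,6,6-trimethylbicyclo[3.1.1]heptan-2-one (9-epi ketone)
Product: 16 (1S,3S,4R,5R)-4-[2,3-bis(triethylsilyloxy)propyl]-3-[(3E)-5-(tert-butyldiphenylsilyloxy)-3-methylpent-3-en-1-yl]-4,6,6-trimethylbicyclo[3.1.1]heptan-2-one in the target series (C11 syn to the gem-dimethyl bridge and cis to C20), via lithium enolate 15 (not isolated)
Conditions: LDA, THF, −78 to 0 °C; then AcOH, THF, −78 °C
Reagents that add atoms: none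
Why: Deprotonation and kinetic protonation: the tetrasubstituted enolate 15 takes up the proton, like any electrophile, from the face away from the gem-dimethyl bridge, which pushes C11 to the bridge side, cis to C20. This sets C9 as in the target without relying on the relative stability of the two epimers.

Step 10
Reactants: 16 (1S,3S,4R,5R)-4-[2,3-bis(triethylsilyloxy)propyl]-3-[(3E)-5-(tert-butyldiphenylsilyloxy)-3-methylpent-3-en-1-yl]-4,6,6-trimethylbicyclo[3.1.1]heptan-2-one
Product: 17 (1S,3S,4R,5R)-3-[(3E)-5-(tert-butyldiphenylsilyloxy)-3-methylpent-3-en-1-yl]-4,6,6-trimethyl-4-[3-oxo-2-(triethylsilyloxy)propyl]bicyclo[3.1.1]heptan-2-one (aldehyde at C3, triethylsilyl ether on C2)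
Conditions: (COCl)2, DMSO, CH2Cl2, −78 to −40 °C; then Et3N, −78 to 0 °C
Reagents that add atoms: none
Why: Swern oxidation of a primary triethylsilyl ether: the chlorosulfonium reagent cleaves the unhindered primary Si–O bond and oxidises the resulting alkoxysulfonium ion to the aldehyde. The secondary triethylsilyl ether, the TBDPS ether and the ketone are left alone.

Step 11
Reactants: 17 (1S,3S,4R,5R)-3-[(3E)-5-(tert-butyldiphenylsilyloxy)-3-methylpent-3-en-1-yl]-4,6,6-trimethyl-4-[3-oxo-2-(triethylsilyloxy)propyl]bicyclo[3.1.1]heptan-2-one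
Product: 18 (1S,3S,4R,5R)-3-[(3E)-5-(tert-butyldiphenylsilyloxy)-3-methylpent-3-en-1-yl]-4-[(2Z)-3-(tert-butyldimethylsilyloxy)-2-(triethylsilyloxy)prop-2-en-1-yl]-4,6,6-trimethylbicyclo[3.1.1]heptan-2-one (C11 syn and C1 anti to the gem-dimethyl bridge)
Conditions: TBSOTf, Et3N, CH2Cl2, −78 °C
Reagents that add atoms: tert-butyldimethylsilyl trifluoromethanesulfonate, CC(C)(C)[Si](C)(C)OS(=O)(=O)C(F)(F)F
Why: Soft enolisation of an α-silyloxy aldehyde: the only α-hydrogen is on C2, so the enediol bis-silyl ether is regiodefined, and the aldehyde is silylated much faster than the hindered C8 ketone. The Z isomer (both oxygens cis) is expected from the cis preference of 1,2-dioxyalkenes and from the bulk of the neopentyl C1.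

Step 12
Reactants: 18 (1S,3S,4R,5R)-3-[(3E)-5-(tert-butyldiphenylsilyloxy)-3-methylpent-3-en-1-yl]-4-[(2Z)-3-(tert-butyldimethylsilyloxy)-2-(triethylsilyloxy)prop-2-en-1-yl]-4,6,6-trimethylbicyclo[3.1.1]heptan-2-one
Product: 22 15-(tert-butyldiphenylsilyloxy)-3-(tert-butyldimethylsilyloxy)-8-(triethylsilyloxy)-17-nor-ent-labda-7,13E-dien-2-one (H5 trans to C20; C11 cis to C20; O3 equatorial), via silyloxocarbenium ion 19 (not isolated), via tertiary C4 cation 20 (not isolated), via ring A oxocarbenium ion 21 (not isolated)
Conditions: TESOTf (0.2 equiv), 2,6-di-tert-butyl-4-methylpyridine (DTBMP, 0.3 equiv), CH2Cl2, −78 to −30 °C; then Et3N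
Reagents that add atoms: triethylsilyl trifluoromethanesulfonate, CC[Si](CC)(CC)OS(=O)(=O)C(F)(F)F (chain carrier: the SiEt3 group on O8 comes from it and it is re-formed from the SiEt3 group on O2, so the net change is an isomerisation)
Why: Proposed new method: TESOTf silylates the C8 carbonyl oxygen (19); the strained C7–C4 bond, which lies almost parallel to the π* orbital of the oxocarbenium ion, then breaks to the tertiary C4 cation and the C7=C8 silyl enol ether (20), C3 of the tethered enediol ether adds to C4, and the ring A oxocarbenium ion 21 passes its SiEt3 group to the carbonyl of the next molecule of 18 (directly or through triflate), so that the promoter turns over and the step is overall an isomerisation. The closest known reaction type is the Lewis-acid opening of 4-substituted pinan-2-ones in which the 2-propyl cation is caught by a tethered phenol oxygen or an arene; capture by a carbon π-nucleophile of the enol ether class in the same event has not been shown. Ring A closes in a 6-endo-trig cation–alkene mode through a chair in which C4 (on C5) and C1 (on C10) are both equatorial on the half-chair of ring B. C3 is the only new stereocentre: in the Z enediol ether O3 is anti to C1 and so becomes equatorial in the chair, and because C3 is α to the new ketone the equatorial ether is also the more stable epimer; the trans ring fusion is not created here but follows from the fixed centres C5 and C10. The step needs alkylation at C4 to outrun attack of C3 on the activated C8 carbonyl (Mukaiyama aldol), enol silylation toward C9 and proton loss from the cation. The aldol would give a bridged adduct with a fully substituted C8 between a bridgehead and two branched carbons and should revert while the ring opening cannot, no amine that could deprotonate C9 is present (DTBMP only traps triflic acid), and the doubly oxygenated alkene sits five atoms from the cation in a chair-ready tether.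

Step 13
Reactants: 22 15-(tert-butyldiphenylsilyloxy)-3-(tert-butyldimethylsilyloxy)-8-(triethylsilyloxy)-17-nor-ent-labda-7,13E-dien-2-one
Product: 23 15-(tert-butyldiphenylsilyloxy)-3-(tert-butyldimethylsilyloxy)-2-oxo-17-nor-ent-labda-7,13E-dien-8-yl trifluoromethanesulfonate
Conditions: CsF, PhNTf2, DME, rt
Reagents that add atoms: N-phenylbis(trifluoromethanesulfonimide), O=S(=O)(N(c1ccccc1)S(=O)(=O)C(F)(F)F)C(F)(F)F
Why: Fluoride cleaves the Si–O bond of the silyl enol ether only (alkyl silyl ethers are stable to CsF in DME). The cesium enolate is sulfonylated on oxygen by PhNTf2 before it can equilibrate, so the C7=C8 position is kept.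

Step 14
Reactants: 23 15-(tert-butyldiphenylsilyloxy)-3-(tert-butyldimethylsilyloxy)-2-oxo-17-nor-ent-labda-7,13E-dien-8-yl trifluoromethanesulfonate
Product: 24 15-(tert-butyldiphenylsilyloxy)-3-(tert-butyldimethylsilyloxy)-ent-labda-7,13E-dien-2-one
Conditions: Pd(PPh3)4 (5 mol %), Me2Zn, THF, 0 °C to rt
Reagents that add atoms: dimethylzinc, C[Zn]C
Why: Negishi coupling: oxidative addition of the alkenyl triflate to zerovalent palladium, transmetalation from zinc and reductive elimination put C17 on C8 with the alkene fixed at C7=C8. Ketone, silyl ethers and the chain alkene are tolerated at room temperature.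

Step 15
Reactants: 24 15-(tert-butyldiphenylsilyloxy)-3-(tert-butyldimethylsilyloxy)-ent-labda-7,13E-dien-2-one
Product: 25 (3S,5S,9R,10S)-3,15-dihydroxylabda-7,13E-dien-2-one
Conditions: HF·pyridine, pyridine, THF, 0 °C to rt
Reagents that add atoms: none
Why: Fluoride-mediated cleavage of both silyl ethers under buffered, non-basic conditions, which spares the α-ketol from base-induced epimerisation or 1,2-carbonyl shift.

Step 16
Reactants: 25 (3S,5S,9R,10S)-3,15-dihydroxylabda-7,13E-dien-2-one
Product: 26 (3S,5S,9R,10S)-3-hydroxy-2-oxolabda-7,13E-dien-15-yl acetate (CNP0164008.1)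
Conditions: Ac2O (1.1 equiv), 2,4,6-collidine, CH2Cl2, −20 to 0 °C
Reagents that add atoms: acetic anhydride, CC(=O)OC(C)=O
Why: Acylation under kinetic control: the unhindered primary allylic hydroxyl reacts much faster than the secondary C3 hydroxyl, which is flanked by the quaternary C4 and the carbonyl group.

## Compound list

1 | tert-butyl(but-3-yn-1-yloxy)dimethylsilane | C#CCCO[Si](C)(C)C(C)(C)C | starting material
2 | [(1E)-4-(tert-butyldimethylsilyloxy)-2-methylbut-1-en-1-yl]dimethylalumane | C[Al](C)/C=C(\C)CCO[Si](C)(C)C(C)(C)C | intermediate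
3 | (2E)-5-(tert-butyldimethylsilyloxy)-3-methylpent-2-en-1-ol | OC/C=C(\C)CCO[Si](C)(C)C(C)(C)C | intermediate
4 | (2E)-5-(tert-butyldimethylsilyloxy)-1-(tert-butyldiphenylsilyloxy)-3-methylpent-2-ene | CC(C)(C)[Si](C)(C)OCC/C(C)=C/CO[Si](c1ccccc1)(c1ccccc1)C(C)(C)C | intermediate
5 | (3E)-5-(tert-butyldiphenylsilyloxy)-3-methylpent-3-en-1-ol | OCC/C(C)=C/CO[Si](c1ccccc1)(c1ccccc1)C(C)(C)C | intermediate
6 | tert-butyl{[(2E)-5-iodo-3-methylpent-2-en-1-yl]oxy}diphenylsilane | ICC/C(C)=C/CO[Si](c1ccccc1)(c1ccccc1)C(C)(C)C | intermediate
7 | (1S,5S)-4,6,6-trimethylbicyclo[3.1.1]hept-3-en-2-one, (1S)-(−)-verbenone | O=C1C=C(C)[C@@H]2C[C@H]1C2(C)C | starting material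
8 | allylmagnesium bromide | C=CC[Mg]Br | starting material
9 | trimethylsilyl enol ether of 10 (C8=C9 enol ether, allyl anti to the gem-dimethyl bridge) | C[Si](C)(C)OC1=C[C@](C)(CC=C)[C@@H]2C[C@H]1C2(C)C | intermediate
10 | (1S,4S,5S)-4,6,6-trimethyl-4-(prop-2-en-1-yl)bicyclo[3.1.1]heptan-2-one (allyl anti to the gem-dimethyl bridge) | O=C1C[C@](C)(CC=C)[C@@H]2C[C@H]1C2(C)C | intermediate
11 | (1S,4S,5S)-4-(2,3-dihydroxypropyl)-4,6,6-trimethylbicyclo[3.1.1]heptan-2-one, both C2 epimers | O=C1C[C@](C)(CC(O)CO)[C@@H]2C[C@H]1C2(C)C | intermediate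
12 | (1S,4S,5S)-4-[2,3-bis(triethylsilyloxy)propyl]-4,6,6-trimethylbicyclo[3.1.1]heptan-2-one, both C2 epimers | O=C1C[C@](C)(CC(O[Si](CC)(CC)CC)CO[Si](CC)(CC)CC)[C@@H]2C[C@H]1C2(C)C | intermediate
13 | lithium enolate of 12 (C8=C9) | [Li]OC1=C[C@](C)(CC(O[Si](CC)(CC)CC)CO[Si](CC)(CC)CC)[C@@H]2C[C@H]1C2(C)C | intermediate
14 | (1S,3R,4R,5R)-4-[2,3-bis(triethylsilyloxy)propyl]-3-[(3E)-5-(tert-butyldiphenylsilyloxy)-3-methylpent-3-en-1-yl]-4,6,6-trimethylbicyclo[3.1.1]heptan-2-one, 9-epi series (C11 anti to the gem-dimethyl bridge, cis to the C1 chain), both C2 epimers | O=C1[C@H](CC/C(C)=C/CO[Si](c3ccccc3)(c3ccccc3)C(C)(C)C)[C@](C)(CC(O[Si](CC)(CC)CC)CO[Si](CC)(CC)CC)[C@@H]2C[C@H]1C2(C)C | intermediate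
15 | lithium enolate of 14 (tetrasubstituted C8=C9) | [Li]OC1=C(CC/C(C)=C/CO[Si](c3ccccc3)(c3ccccc3)C(C)(C)C)[C@](C)(CC(O[Si](CC)(CC)CC)CO[Si](CC)(CC)CC)[C@@H]2C[C@H]1C2(C)C | intermediate
16 | (1S,3S,4R,5R)-4-[2,3-bis(triethylsilyloxy)propyl]-3-[(3E)-5-(tert-butyldiphenylsilyloxy)-3-methylpent-3-en-1-yl]-4,6,6-trimethylbicyclo[3.1.1]heptan-2-one, target series (C11 syn to the gem-dimethyl bridge, cis to C20), both C2 epimers | O=C1[C@@H](CC/C(C)=C/CO[Si](c3ccccc3)(c3ccccc3)C(C)(C)C)[C@](C)(CC(O[Si](CC)(CC)CC)CO[Si](CC)(CC)CC)[C@@H]2C[C@H]1C2(C)C | intermediate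
17 | (1S,3S,4R,5R)-3-[(3E)-5-(tert-butyldiphenylsilyloxy)-3-methylpent-3-en-1-yl]-4,6,6-trimethyl-4-[3-oxo-2-(triethylsilyloxy)propyl]bicyclo[3.1.1]heptan-2-one (C3 aldehyde, C2–OTES, C8 ketone), both C2 epimers | O=C1[C@@H](CC/C(C)=C/CO[Si](c3ccccc3)(c3ccccc3)C(C)(C)C)[C@](C)(CC(O[Si](CC)(CC)CC)C=O)[C@@H]2C[C@H]1C2(C)C | intermediate
18 | (1S,3S,4R,5R)-3-[(3E)-5-(tert-butyldiphenylsilyloxy)-3-methylpent-3-en-1-yl]-4-[(2Z)-3-(tert-butyldimethylsilyloxy)-2-(triethylsilyloxy)prop-2-en-1-yl]-4,6,6-trimethylbicyclo[3.1.1]heptan-2-one | O=C1[C@@H](CC/C(C)=C/CO[Si](c3ccccc3)(c3ccccc3)C(C)(C)C)[C@](C)(C/C(O[Si](CC)(CC)CC)=C/O[Si](C)(C)C(C)(C)C)[C@@H]2C[C@H]1C2(C)C | intermediate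
19 | O8-triethylsilyl oxocarbenium ion of 18 | CC[Si](CC)(CC)[O+]=C1[C@@H](CC/C(C)=C/CO[Si](c3ccccc3)(c3ccccc3)C(C)(C)C)[C@](C)(C/C(O[Si](CC)(CC)CC)=C/O[Si](C)(C)C(C)(C)C)[C@@H]2C[C@H]1C2(C)C | intermediate
20 | ring-opened tertiary C4 cation with C7=C8 triethylsilyl enol ether | CC[Si](CC)(CC)OC1=CC[C@H]([C+](C)C)[C@@](C)(C/C(O[Si](CC)(CC)CC)=C/O[Si](C)(C)C(C)(C)C)[C@@H]1CC/C(C)=C/CO[Si](c2ccccc2)(c2ccccc2)C(C)(C)C | intermediate
21 | cyclised decalin with O2-triethylsilyl oxocarbenium ion | CC(C)(C)[Si](c1ccccc1)(c1ccccc1)OC/C=C(\C)CC[C@@H]1C(O[Si](CC)(CC)CC)=CC[C@@H]2C(C)(C)[C@H](O[Si](C)(C)C(C)(C)C)C(=[O+][Si](CC)(CC)CC)C[C@@]12C | intermediate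
22 | 15-(tert-butyldiphenylsilyloxy)-3-(tert-butyldimethylsilyloxy)-8-(triethylsilyloxy)-17-nor-ent-labda-7,13E-dien-2-one | CC(C)(C)[Si](c1ccccc1)(c1ccccc1)OC/C=C(\C)CC[C@@H]1C(O[Si](CC)(CC)CC)=CC[C@@H]2C(C)(C)[C@H](O[Si](C)(C)C(C)(C)C)C(=O)C[C@@]12C | intermediate
23 | 15-(tert-butyldiphenylsilyloxy)-3-(tert-butyldimethylsilyloxy)-2-oxo-17-nor-ent-labda-7,13E-dien-8-yl triflate | CC(C)(C)[Si](c1ccccc1)(c1ccccc1)OC/C=C(\C)CC[C@@H]1C(OS(=O)(=O)C(F)(F)F)=CC[C@@H]2C(C)(C)[C@H](O[Si](C)(C)C(C)(C)C)C(=O)C[C@@]12C | intermediate
24 | 15-(tert-butyldiphenylsilyloxy)-3-(tert-butyldimethylsilyloxy)-ent-labda-7,13E-dien-2-one | CC(C)(C)[Si](c1ccccc1)(c1ccccc1)OC/C=C(\C)CC[C@@H]1C(C)=CC[C@@H]2C(C)(C)[C@H](O[Si](C)(C)C(C)(C)C)C(=O)C[C@@]12C | intermediate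
25 | (3S,5S,9R,10S)-3,15-dihydroxylabda-7,13E-dien-2-one | OC/C=C(\C)CC[C@@H]1C(C)=CC[C@@H]2C(C)(C)[C@H](O)C(=O)C[C@@]12C | intermediate
26 | (3S,5S,9R,10S)-3-hydroxy-2-oxolabda-7,13E-dien-15-yl acetate | CC(=O)OC/C=C(\C)CC[C@@H]1C(C)=CC[C@@H]2C(C)(C)[C@H](O)C(=O)C[C@@]12C | target

## Step count and least certain steps

Total step count: 16. Longest linear sequence: 13 steps (steps 1–4, then 8–16). From verbenone 7 the sequence is 12 steps (steps 5–16).

**Step 12 (key step, proposed new method).** Most likely to go wrong: the C4 cation loses a proton to an isopropenyl group before C3 reaches it, or C3 adds to the activated C8 carbonyl instead, or the ketone is merely enol-silylated toward C9. All three are established pathways of simpler pinanones and of silyl-activated ketones, whereas the C–C capture asked for here is not. Promoter loading and temperature are the first things to vary.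
Fallback (known reactions only): ionisation and C–C bond formation are separated. From ketone 16, TiCl4 in CH2Cl2 at −78 °C should open the cyclobutane in the way known for pinan-2-ones, the chloride of the Lewis acid capturing the cation. After aqueous work-up this gives the ring-opened chloro ketone F1 (C8 ketone, 2-chloropropan-2-yl group on C5). Swern oxidation of the primary triethylsilyl ether, as in step 10, gives aldehyde F2. TBSOTf/Et3N at −78 °C (aldehyde) followed by TESOTf/Et3N at 0 °C (C8 ketone, toward the unhindered C7) gives the bis(silyl enol ether) F3, which still holds the tertiary chloride. ZnCl2-catalysed ionisation of the chloride (Reetz tert-alkylation of a silyl enol ether) then forms C3–C4 and comes back to the route at 22.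

**Step 8 (alkylation).** Most likely to go wrong: the enolate, hindered by the neighbouring quaternary C10, acts as a base on the homoallylic iodide (E2 to a conjugated diene) or reacts too slowly.
Fallback: from ketone 12, condensation with Me2NNH2 gives the N,N-dimethylhydrazone F4. Its lithium azaenolate (LDA), a stronger carbon nucleophile than the ketone enolate, is alkylated with 6 to the hydrazone F5 (Corey–Enders alkylation). Hydrolysis with Cu(OAc)2 in aqueous THF comes back at 14.

**Step 9 (C9 correction).** Most likely to go wrong: incomplete deprotonation of the C9–H, which sits under the gem-dimethyl bridge, or partial equilibration of the kinetic epimer during the quench.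
Fallback: from 14, soft enolisation with TMSOTf/Et3N gives the tetrasubstituted trimethylsilyl enol ether F6; here the proton is lost from an oxocarbenium ion and not taken by an amide base. MeLi then releases enolate 15 free of amine, and protonation as in step 9 comes back at 16.

**Step 13 (enol triflate).** Most likely to go wrong: proton transfer from C1 or C3 of the C2 ketone to the cesium enolate, which would move the enolate or return the C8 ketone, and partial loss of the C3 silyl group to fluoride.
Fallback: the C2 ketone is masked. From 22, LiBH4 reduces the C2 ketone to the alcohol F7 (either epimer), and TESCl/imidazole gives the 2-O-triethylsilyl ether F8. CsF/PhNTf2, now without an enolisable ketone, gives the triflate F9, and Pd(PPh3)4/Me2Zn gives the C8-methyl compound F10. PPTS/MeOH removes the secondary triethylsilyl ether to the alcohol F11, and Dess–Martin oxidation comes back at 24.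

**Step 5 (conjugate allylation).** Most likely to go wrong: 1,2-addition of the allyl nucleophile to the carbonyl, since allyl metals are the least biased toward the conjugate mode and the β-carbon is fully substituted.
Fallback: the 1,2-addition is used on purpose. From 7 and 8 without copper, the tertiary allylic alcohol F12 forms (allyl anti to the bridge). KH/18-crown-6 in THF then triggers an anionic oxy-Cope rearrangement that moves the allyl group suprafacially to C10 on the same face, and protonation of the enolate comes back at 10.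

## Further compounds

F1 | step 12 | ring-opened chloro ketone: cyclohexanone with 2-chloropropan-2-yl on C5, bis(triethylsilyloxy)propyl and methyl on C10, side chain on C9 | O=C1CC[C@H](C(C)(C)Cl)[C@@](C)(CC(O[Si](CC)(CC)CC)CO[Si](CC)(CC)CC)[C@@H]1CC/C(C)=C/CO[Si](c2ccccc2)(c2ccccc2)C(C)(C)C
F2 | step 12 | ring-opened chloro keto aldehyde (C3 aldehyde, C2–OTES) | O=C1CC[C@H](C(C)(C)Cl)[C@@](C)(CC(O[Si](CC)(CC)CC)C=O)[C@@H]1CC/C(C)=C/CO[Si](c2ccccc2)(c2ccccc2)C(C)(C)C
F3 | step 12 | ring-opened tertiary chloride with C7=C8 triethylsilyl enol ether and Z enediol bis-silyl ether | CC[Si](CC)(CC)OC1=CC[C@H](C(C)(C)Cl)[C@@](C)(C/C(O[Si](CC)(CC)CC)=C/O[Si](C)(C)C(C)(C)C)[C@@H]1CC/C(C)=C/CO[Si](c2ccccc2)(c2ccccc2)C(C)(C)C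
F4 | step 8 | N,N-dimethylhydrazone of 12 | CN(C)N=C1C[C@](C)(CC(O[Si](CC)(CC)CC)CO[Si](CC)(CC)CC)[C@@H]2C[C@H]1C2(C)C
F5 | step 8 | N,N-dimethylhydrazone of 14 | CN(C)N=C1[C@H](CC/C(C)=C/CO[Si](c3ccccc3)(c3ccccc3)C(C)(C)C)[C@](C)(CC(O[Si](CC)(CC)CC)CO[Si](CC)(CC)CC)[C@@H]2C[C@H]1C2(C)C
F6 | step 9 | tetrasubstituted trimethylsilyl enol ether of 14 (C8=C9) | C[Si](C)(C)OC1=C(CC/C(C)=C/CO[Si](c3ccccc3)(c3ccccc3)C(C)(C)C)[C@](C)(CC(O[Si](CC)(CC)CC)CO[Si](CC)(CC)CC)[C@@H]2C[C@H]1C2(C)C
F7 | step 13 | 2-alcohol of 22 (either C2 epimer) | CC(C)(C)[Si](c1ccccc1)(c1ccccc1)OC/C=C(\C)CC[C@@H]1C(O[Si](CC)(CC)CC)=CC[C@@H]2C(C)(C)[C@H](O[Si](C)(C)C(C)(C)C)C(O)C[C@@]12C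
F8 | step 13 | 2-O-triethylsilyl ether of F7 | CC(C)(C)[Si](c1ccccc1)(c1ccccc1)OC/C=C(\C)CC[C@@H]1C(O[Si](CC)(CC)CC)=CC[C@@H]2C(C)(C)[C@H](O[Si](C)(C)C(C)(C)C)C(O[Si](CC)(CC)CC)C[C@@]12C
F9 | step 13 | C8 enol triflate with 2-O-triethylsilyl ether | CC(C)(C)[Si](c1ccccc1)(c1ccccc1)OC/C=C(\C)CC[C@@H]1C(OS(=O)(=O)C(F)(F)F)=CC[C@@H]2C(C)(C)[C@H](O[Si](C)(C)C(C)(C)C)C(O[Si](CC)(CC)CC)C[C@@]12C
F10 | step 13 | C8-methyl compound with 2-O-triethylsilyl ether | CC(C)(C)[Si](c1ccccc1)(c1ccccc1)OC/C=C(\C)CC[C@@H]1C(C)=CC[C@@H]2C(C)(C)[C@H](O[Si](C)(C)C(C)(C)C)C(O[Si](CC)(CC)CC)C[C@@]12C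
F11 | step 13 | C8-methyl 2-alcohol (2-hydroxy analogue of 24) | CC(C)(C)[Si](c1ccccc1)(c1ccccc1)OC/C=C(\C)CC[C@@H]1C(C)=CC[C@@H]2C(C)(C)[C@H](O[Si](C)(C)C(C)(C)C)C(O)C[C@@]12C
F12 | step 5 | (1S,2S,5S)-4,6,6-trimethyl-2-(prop-2-en-1-yl)bicyclo[3.1.1]hept-3-en-2-ol (allyl anti to the gem-dimethyl bridge) | O[C@@]1(CC=C)C=C(C)[C@@H]2C[C@H]1C2(C)C
A1 | alternative 1 | methyl 3-[5-(tert-butyldimethylsilyloxy)-2,6,6-trimethyl-4-oxocyclohex-2-en-1-yl]propanoate (ring A enone) | COC(=O)CC[C@H]1C(C)=CC(=O)[C@@H](O[Si](C)(C)C(C)(C)C)C1(C)C
A2 | alternative 1 | allene (propa-1,2-diene) | C=C=C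
A3 | alternative 1 | cis-fused methylenecyclobutane photoadduct | COC(=O)CC[C@H]1[C@]2(C)CC(=C)[C@@H]2C(=O)[C@@H](O[Si](C)(C)C(C)(C)C)C1(C)C
A4 | alternative 2 | acyclic enyne with C7≡C8 alkyne, E C9=C10 alkene and C1=C2 trimethylsilyl enol ether | CC(=O)OC/C=C(\C)CC/C=C(\C)[C@H](CC#CC)C(C)(C)[C@H](O[Si](C)(C)C(C)(C)C)C(=C)O[Si](C)(C)C
A5 | alternative 2 | (triphenylphosphine)gold bis(trifluoromethanesulfonyl)imide, Ph3PAuNTf2 | FC(F)(F)S(=O)(=O)N([Au-][P+](c1ccccc1)(c1ccccc1)c1ccccc1)S(=O)(=O)C(F)(F)F
A6 | alternative 2 | 3-O-tert-butyldimethylsilyl ether of the target | CC(=O)OC/C=C(\C)CC[C@@H]1C(C)=CC[C@@H]2C(C)(C)[C@H](O[Si](C)(C)C(C)(C)C)C(=O)C[C@@]12C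
A7 | alternative 3 | andrographolide | C[C@@]12CC[C@H]([C@@]([C@H]1CCC(=C)[C@H]2C/C=C/3\[C@@H](COC3=O)O)(C)CO)O
A8 | alternative 3 | 3-O-silyl 15,16-dinor-ent-labd-7-en-13-yne (terminal C13≡C14 alkyne) | C#CCC[C@@H]1C(C)=CC[C@@H]2C(C)(C)[C@H](O[Si](C)(C)C(C)(C)C)CC[C@@]12C
A9 | alternative 3 | (E)-alkenyldimethylalane from A8 (aluminium on C14, methyl on C13) | C[Al](C)/C=C(\C)CC[C@@H]1C(C)=CC[C@@H]2C(C)(C)[C@H](O[Si](C)(C)C(C)(C)C)CC[C@@]12C
A10 | alternative 3 | formaldehyde | C=O
A11 | alternative 3 | 3-O-silyl ent-labda-7,13E-dien-15-ol | OC/C=C(\C)CC[C@@H]1C(C)=CC[C@@H]2C(C)(C)[C@H](O[Si](C)(C)C(C)(C)C)CC[C@@]12C
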